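Minutes per turn of the catalyst was the unit I reckoned in. By cycle time (the usual turnover time) I meant the catalyst's fraction of the charge divided by the fraction of the charge turned into target per minute: the time one catalyst takes to deliver one target.

| setting | spring | autumn | summer | oak | elm | birch | maple |
|---|---|---|---|---|---|---|---|
| starting material | 0.22 M (fed, over 30 s) | 0.22 M (fed, over 30 s) | 0.22 M (fed, over 30 s) | 0.22 M (fed, over 30 s) | 0.22 M (fed, over 30 s) | 0.22 M (fed, over 30 s) | 0.22 M (fed, over 30 s) |
| coupling partner | 0.264 M | 0.264 M | 0.25 M | 0.200 M | 0.264 M | 0.264 M | 0.264 M |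
| free catalyst | 4.4 mM | 7.7 mM | 11 mM | 8.0 mM | 11 mM | 11 mM | 6.0 mM |
| temperature | 0 °C | 15 °C | 0 °C | 25 °C | 25 °C | 5 °C | 25 °C |
| remark | run made earlier | run made earlier | run made earlier |  |  |  |  |
| time |  |  |  | 2.5 min | 2.5 min | 2.5 min | 2.5 min |

| run | time / min | target / % |
|---|---|---|
| spring | 0.667 | 0.9 |
| spring | 1.00 | 0.6 |
| spring | 1.50 | 0 |
| spring | 2.50 | 0 |
| spring | 3.00 | 2.1 |
| spring | 5.00 | 2.9 |
| spring | 8.00 | 4.9 |
| autumn | 0.250 | 0 |
| autumn | 0.667 | 1.6 |
| autumn | 1.00 | 3.7 |
| autumn | 1.50 | 5.9 |
| autumn | 2.50 | 9.1 |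
| autumn | 3.00 | 14.9 |
| autumn | 4.00 | 21.5 |
| summer | 1.50 | 1.3 |
| summer | 3.00 | 3.5 |
| summer | 5.00 | 4.9 |
| summer | 6.00 | 8.2 |
| summer | 8.00 | 10.3 |

(scatter of a reading: 1 percentage point)

- ranking by amount of target, in percent of the starting material charged, from high to low, at 2.5 min (oak / elm / birch / maple)
- the amount of target, in percent of the starting material charged of the flask you put first, at 2.5 min
- the amount of target, in percent of the starting material charged of the flask you put last, at 2.5 min

I took each slope from the first to the last reading that showed target. The spring run held catalyst at 2.00% of the charge and gave a cycle time of 3.67 min. The summer run, at the same temperature with 5.00% and with 0.25 M of coupling partner against 0.264 M, gave 3.61 min, about the same, both being readings with a scatter of 1 percentage point. So at one temperature I took the amount of target to be the catalyst fraction times the number of cycles. The autumn run, at 15 °C, gave 0.586 min, shorter than in summer.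

Birch lies a third of the way from 0 °C to 15 °C, so spacing the cycle time evenly on a logarithmic scale gave 1.97 min. Taking the dosing time as the lag, I reckoned 1.02 cycles for birch, or 5.08% target. Elm and maple share partner and temperature, so I expected elm to beat maple by their catalyst ratio, 1.83. Oak, at 3.64% catalyst, stood between them in catalyst but held less coupling partner, so I placed it second and held that loosely. Carrying the temperature factor on to 25 °C gave 0.174 min and 57.3% for elm, a long extrapolation from two slopes that I held loosely.

The forecast put elm > oak > maple > birch, with 38% on top, less than my figure for elm, and 5% last; of the middle it said “Oak versus maple is nearly a tie”.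

The flasks gave elm > oak > maple > birch, with 41.0%, 27.0%, 23.1% and 4.82%.

    coupling partner + free catalyst → catalyst intermediate A (k = 0.780 M⁻¹ s⁻¹, Ea = 59.0 kJ mol⁻¹)
    catalyst intermediate A → by-product + catalyst intermediate B (k = 0.300 s⁻¹, Ea = 67.0 kJ mol⁻¹)
    catalyst intermediate B ⇌ catalyst intermediate C (K = 1.30, k = 0.300 s⁻¹, Ea = 77.0 kJ mol⁻¹, ΔH = −48.0 kJ mol⁻¹)
    starting material + catalyst intermediate C ⇌ catalyst intermediate D (K = 450 M⁻¹, k = 110 M⁻¹ s⁻¹, Ea = 41.0 kJ mol⁻¹, ΔH = 4.00 kJ mol⁻¹)
    catalyst intermediate D → catalyst intermediate E (k = 0.260 s⁻¹, Ea = 69.0 kJ mol⁻¹)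
    catalyst intermediate E → free catalyst + target (k = 12.0 s⁻¹, Ea = 67.0 kJ mol⁻¹)
    starting material + target → side product (k = 0.00340 M⁻¹ s⁻¹, Ea = 76.0 kJ mol⁻¹)
    (constants at 25 °C)

At 2.5 min, elm still held starting material (54.8%) and coupling partner (62.1%), and its catalyst was still going round, 41.6% free and 20.8% as catalyst intermediate D. Its target counts as 8.21 cycles, a cycle time of 0.244 min after the dosing time, against the 0.174 min I had carried on to 25 °C and the 3.67 min read in the spring run at 0 °C, and maple made 8.48 cycles. Birch, with elm's catalyst fraction, made 0.964 cycles, a cycle time of 2.08 min, with 93.8% of its starting material still standing.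

The data stem from a simulated flask with constants of no real substance.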